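**Assumption:** the target is taken as the free hydrogen sulfate shown in the SMILES. Alkyl hydrogen sulfates are best handled in water, so the acid is set free only in the last step; an alkali salt would be the form for storage. Atom numbers used throughout: ring C1–C6 with the chain on C1, Br on C2 and C3, OH on C4 and C5, H on C6; chain C7 (benzylic) and C8 (CH2O).

## The problem

Target 8 is a benzene ring with five substituents on contiguous carbons: the 2-(sulfooxy)ethyl chain on C1, bromine on C2 and C3, hydroxyl on C4 and C5, and only C6–H left. It has no stereocentre and no ring to close, so the task is regiocontrol and functional-group timing. The two bromines are vicinal; electrophilic bromination of a 4-alkylcatechol derivative is expected to put the first bromine on C2 (para to the oxygen on C5), but the second must choose between C3, next to that bromine, and C6, next to the activating alkyl group, so the 2,3-pattern cannot be relied on. The chain ends in a primary alkyl sulfate monoester while two more acidic phenols stay free, so a late O-sulfation would have to tell three hydroxyl groups apart. The sulfate monoester tolerates base and dilute aqueous acid but not strong Lewis acids or acid in dry organic media; the aryl bromides rule out hydrogenolysis and dissolving metals; the free catechol is air-sensitive in base and must be unveiled last under mild aqueous conditions. The feature the plan exploits is that C1 and C2 are neighbours that are each para to one catechol oxygen (C1 to the oxygen on C4, C2 to the oxygen on C5): replacing the C1–C7 bond by C1–Br gives the mirror-symmetric 4,5-dibromocatechol ether 2 with two equivalent C–Br bonds, and the atoms C7–C8–O–S of the chain are the opened form of the five-membered ring of ethylene sulfate 3. One bromine–magnesium exchange on 2 and opening of 3 (step 2) therefore forms C1–C7, keeps the bromine on C2 and places the sulfate on the aliphatic oxygen without any sulfation; C3 is then the only ring C–H flanked by a bromine and an acetal oxygen, ready for directed metalation.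

## Retrosynthesis

**8 ⇒ 7 (two aryl O–CH2 bonds).** The catechol is released last. Methoxymethyl acetals are preferred to methyl ethers (cleavage needs boron trihalides, which a sulfate monoester should not survive), to benzyl ethers (hydrogenolysis would also remove the C–Br bonds) and to silyl ethers (no directing power for step 3). 7 differs from 8 only by the two acetals and the counter-ion. The forward step needs acetal hydrolysis to outrun sulfate hydrolysis; dilute aqueous acid should achieve this because 7 is a water-soluble salt.

**7 ⇒ 5 (C3–Br).** In 5, C3–H is the only ring hydrogen between a bromine (C2) and an acetal oxygen (C4); C6–H has the alkyl chain as its other neighbour. A lithium amide base and an electrophilic bromine source should therefore set the C3–Br bond through acidity and chelation, avoiding the C3/C6 competition of an electrophilic bromination. The cut is placed after the key step on purpose: with C3 already brominated, the metal at C1 would have to come from the outer one of three adjacent C–Br bonds, where exchange prefers the inner or the oxygen-flanked bromine. The forward step asks that the base leave the sulfate anion alone and that the ortho-bromoaryllithium 6 be kept cold.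

**5 ⇒ 2 + 3 (C1–C7, key disconnection).** Cutting C7–C8 would need a benzylic nucleophile and a one-carbon sulfate electrophile, and cutting O–S leads back to a chemoselective sulfation. The C1–C7 cut gives an aryl nucleophile at C1 (arylmagnesium 4, from exchange on either of the two equivalent bromines of 2) and a two-carbon electrophile that already holds the sulfate (3). 2 has no chain, no sulfur and a mirror plane; 3 is a commercial five-membered ring. The forward reaction must stop after one exchange, keep C2–Br in 4, and attack 3 at carbon.

**2 ⇒ 1 (two O–CH2 bonds).** 1 is the commercial double-bromination product of catechol, the only electrophilic substitution behind the scheme, and its para,para outcome is unambiguous. Acetal formation masks the acidic hydroxyls for the organometallic steps and installs the directing oxygen for step 3.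

## Roads not taken

**Alternative 1:** the most obvious route cuts C2–Br, C3–Br and the O–S bond. Forward: double electrophilic bromination of commercial 2-(3,4-dimethoxyphenyl)ethanol A1 to the 2,3-dibromide A2, ether cleavage, then O-sulfation with an SO3–amine complex. The chosen plan is better for two reasons:
- (a) The second bromine must enter between Br and OMe (C3) in competition with C6, which is ortho to an OMe and to the activating alkyl chain, so the 2,6-dibromide A3 is an expected contaminant.
- (b) Ether cleavage must precede sulfation, after which one aliphatic hydroxyl has to be sulfated beside two more acidic phenols; this forces a protect–sulfate–deprotect detour and more than four steps.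

**Alternative 2:** cut C7–C8 (one-carbon homologation) and let an aldehyde control the bromination. Forward: vanillin A4 is brominated ortho to its free hydroxyl (the future C3), then para to the methoxy group (the future C2) while the formyl group deactivates C6, and O-methylated to 2,3-dibromo-4,5-dimethoxybenzaldehyde A5. Methoxymethylene Wittig homologation, hydrolysis and hydride reduction give A2. The bromine pattern is secure, but about six steps are spent reaching A2, the formyl carbon that served as control element must then be extended by one carbon, and the route joins alternative 1 with the same ether-cleavage and sulfation problem. The chosen plan draws equal regiochemical certainty from symmetry and metalation and brings C7, C8 and the sulfate in one step.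

**Alternative 3:** build the ring by cutting C1–C2 and C3–C4 in a Diels–Alder/aromatisation. Forward: 3-alkoxyfuran A6 (methoxy on the future C5, chain on the future C1) adds dibromoacetylene A7. The 7-oxanorbornadiene should open at the chain-bearing bridgehead, where the cation is conjugated with the methoxy enol ether, and aromatise to phenol A8 with all five substituents placed by the cycloaddition. Against it: A7 is an explosive, air-sensitive alkyne and not an activated dienophile, and A6 needs its own multistep synthesis, so the precursors are not simpler than the product. A8 would still need ether cleavage and O-sulfation. The chosen plan starts from an intact commercial benzene ring and needs four steps.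

Key step: step 2

## Steps

**Step 1**
Reactants: 1 4,5-dibromobenzene-1,2-diol
Product: 2 1,2-dibromo-4,5-bis(methoxymethoxy)benzene
Conditions: MOMCl (2.5 equiv), iPr2NEt (3 equiv), CH2Cl2, 0 °C to rt
Reagents that add atoms: chloromethyl methyl ether (MOMCl), COCCl
Why: Double O-alkylation of the catechol with an α-chloro ether (Williamson-type acetal formation); the amine only scavenges HCl and the aryl bromides are inert. The two acetals mask the acidic hydroxyls for steps 2 and 3 and supply the directing oxygen for step 3.

**Step 2**
Reactants: 2 1,2-dibromo-4,5-bis(methoxymethoxy)benzene; 3 1,3,2-dioxathiolane 2,2-dioxide (ethylene sulfate)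
Product: 5 lithium 2-[2-bromo-4,5-bis(methoxymethoxy)phenyl]ethyl sulfate, via arylmagnesium chloride 4 (not isolated)
Conditions: iPrMgCl·LiCl (1.05 equiv), THF, −15 to 0 °C; then CuI (10 mol %), 3 (1.5 equiv), −30 to 0 °C; aq. LiCl work-up
Reagents that add atoms: isopropylmagnesium chloride–lithium chloride (iPrMgCl·LiCl), CC(C)[Mg]Cl.[Li+].[Cl-]
Why: Bromine–magnesium exchange on 2 is degenerate (its two C–Br bonds are mirror images), is favoured by the inductive stabilisation that the remaining ortho-bromine gives the aryl anion, and should stop after one exchange because a second would place two carbanionic centres on adjacent carbons. Arylmagnesium 4 should keep its ortho-bromine at or below 0 °C, since loss of magnesium halide to an aryne needs warming, so C2–Br is retained. Transmetalation to copper gives a soft aryl nucleophile that attacks one CH2 of 3 in an SN2 ring opening; ring strain and the sulfate leaving group make 3 behave like an activated epoxide. This forms the C1–C7 bond and frees the C8–O–SO3 monoester anion in the same event, so the sulfate sits on the aliphatic oxygen by construction, and the monoester anion is too poor a leaving group to be displaced again. The closest known reaction types are the copper-catalysed opening of 1,2-cyclic sulfates by Grignard reagents and the C-alkylation of aryl Grignard reagents by dialkyl sulfates. No ring is closed and no stereocentre is formed. The selectivities needed are single versus double exchange (secured by the deactivation just described), attack at carbon versus sulfur (secured by the soft organocopper and the unhindered primary carbon) and outrunning chloride opening of 3 (secured by low temperature, copper catalysis and an excess of 3).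

**Step 3**
Reactants: 5 lithium 2-[2-bromo-4,5-bis(methoxymethoxy)phenyl]ethyl sulfate
Product: 7 lithium 2-[2,3-dibromo-4,5-bis(methoxymethoxy)phenyl]ethyl sulfate, via C3-aryllithium 6 (not isolated)
Conditions: LiN(iPr)2 (1.3 equiv), THF, −78 °C, 1 h; then BrCl2C–CCl2Br (1.4 equiv), −78 to −40 °C
Reagents that add atoms: 1,2-dibromo-1,1,2,2-tetrachloroethane, BrC(Cl)(Cl)C(Cl)(Cl)Br
Why: Directed ortho-metalation: C3–H is the only ring hydrogen acidified by an adjacent bromine (C2) and held by a chelating acetal oxygen (C4), so the lithium amide should remove it in preference to C6–H, whose other neighbour is the alkyl chain; the sulfate monoanion has no acidic hydrogen and is a poor leaving group. Aryllithium 6 is kept at −78 °C to prevent loss of LiBr and is quenched by bromine transfer from the perhaloethane, which fragments to tetrachloroethene.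

**Step 4**
Reactants: 7 lithium 2-[2,3-dibromo-4,5-bis(methoxymethoxy)phenyl]ethyl sulfate
Product: 8 2-(2,3-dibromo-4,5-dihydroxyphenyl)ethyl hydrogen sulfate
Conditions: 1 M aq. HCl, argon, 40 °C; then Dowex 50W (H+ form), H2O, 0 °C; freeze-drying
Reagents that add atoms: none
Why: Specific-acid-catalysed hydrolysis of the two aryl methoxymethyl acetals through the oxygen-stabilised cation and the hemiacetal; in dilute aqueous acid at 40 °C a primary alkyl sulfate monoester should hydrolyse far more slowly, and water as the only solvent (7 is a water-soluble salt) avoids the solvolytic loss of sulfate expected in dry organic acid. The aryl bromides are inert, argon protects the catechol, and the resin exchanges Li+ for H+ to give the hydrogen sulfate.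

## Compound list

1 | 4,5-dibromobenzene-1,2-diol | Oc1cc(Br)c(Br)cc1O | starting material
2 | 1,2-dibromo-4,5-bis(methoxymethoxy)benzene | COCOc1cc(Br)c(Br)cc1OCOC | intermediate
3 | 1,3,2-dioxathiolane 2,2-dioxide (ethylene sulfate) | O=S1(=O)OCCO1 | starting material
4 | [2-bromo-4,5-bis(methoxymethoxy)phenyl]magnesium chloride | COCOc1cc(Br)c([Mg]Cl)cc1OCOC | intermediate
5 | lithium 2-[2-bromo-4,5-bis(methoxymethoxy)phenyl]ethyl sulfate | [Li+].[O-]S(=O)(=O)OCCc1cc(OCOC)c(OCOC)cc1Br | intermediate
6 | lithium 2-[2-bromo-3-lithio-4,5-bis(methoxymethoxy)phenyl]ethyl sulfate | [Li+].[O-]S(=O)(=O)OCCc1cc(OCOC)c(OCOC)c([Li])c1Br | intermediate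
7 | lithium 2-[2,3-dibromo-4,5-bis(methoxymethoxy)phenyl]ethyl sulfate | [Li+].[O-]S(=O)(=O)OCCc1cc(OCOC)c(OCOC)c(Br)c1Br | intermediate
8 | 2-(2,3-dibromo-4,5-dihydroxyphenyl)ethyl hydrogen sulfate | O=S(=O)(O)OCCc1cc(O)c(O)c(Br)c1Br | target

## Step count and risk

Total step count: 4. Longest linear sequence: 4 steps (1 → 2 → 5 → 7 → 8).

**Step 2 (key step).** Most likely failure: the cyclic sulfate is consumed by chloride from the magnesium and lithium salts, or the aryl nucleophile attacks sulfur instead of carbon, so that the C1–C7 bond does not form; warming could also cause loss of the ortho-bromine from 4 through aryne formation. The fallback sets out from 2 and comes back at 5. Arylmagnesium 4 is generated as before and opens oxirane under CuI catalysis to give 2-[2-bromo-4,5-bis(methoxymethoxy)phenyl]ethanol F1. Its single free hydroxyl (both phenols are masked) is sulfated with SO3·pyridine and the salt is neutralised with LiOH to give 5. This gives up one-step delivery of the sulfate but keeps the symmetry-based regiocontrol.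

**Step 3.** Most likely failure: slow or incomplete ring lithiation because the lithium sulfate salt dissolves poorly or aggregates at −78 °C, base-induced elimination of sulfate from the 2-arylethyl chain, or loss of LiBr from 6 if the mixture warms. The fallback sets out from 2 and comes back at 7. Alcohol F1 is made as in the step 2 fallback and silylated (tBuMe2SiCl, imidazole) to its tert-butyldimethylsilyl ether F2. The same lithiation and bromination on this neutral, ether-soluble substrate give the C3-brominated silyl ether F3. Desilylation with Bu4NF gives 2-[2,3-dibromo-4,5-bis(methoxymethoxy)phenyl]ethanol F4, and SO3·pyridine followed by LiOH gives 7.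

**Step 4.** Most likely failure: acid-catalysed loss of the sulfate competing with acetal hydrolysis, or recombination of released formaldehyde with the electron-rich C6 position of the free catechol. The fallback sets out from 7 and comes back at 8. Solvolysis is driven to completion in methanolic HCl, which removes both acetals (as the dimethyl acetal of formaldehyde) and the sulfate, to give 2-(2,3-dibromo-4,5-dihydroxyphenyl)ethanol F5. The catechol is masked transiently as the cyclic phenylboronate F6 (phenylboronic acid, toluene, azeotropic removal of water). The only free hydroxyl is sulfated with SO3·pyridine to the pyridinium sulfate F7, and water with the H+ resin hydrolyses the boronate to give 8.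

## Further compounds

F1 | step 2 | 2-[2-bromo-4,5-bis(methoxymethoxy)phenyl]ethanol | OCCc1cc(OCOC)c(OCOC)cc1Br
F2 | step 3 | tert-butyl{2-[2-bromo-4,5-bis(methoxymethoxy)phenyl]ethoxy}dimethylsilane | CC(C)(C)[Si](C)(C)OCCc1cc(OCOC)c(OCOC)cc1Br
F3 | step 3 | tert-butyl{2-[2,3-dibromo-4,5-bis(methoxymethoxy)phenyl]ethoxy}dimethylsilane | CC(C)(C)[Si](C)(C)OCCc1cc(OCOC)c(OCOC)c(Br)c1Br
F4 | step 3 | 2-[2,3-dibromo-4,5-bis(methoxymethoxy)phenyl]ethanol | OCCc1cc(OCOC)c(OCOC)c(Br)c1Br
F5 | step 4 | 2-(2,3-dibromo-4,5-dihydroxyphenyl)ethanol | OCCc1cc(O)c(O)c(Br)c1Br
F6 | step 4 | 2-(6,7-dibromo-2-phenyl-1,3,2-benzodioxaborol-5-yl)ethanol | OCCc1cc2OB(c3ccccc3)Oc2c(Br)c1Br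
F7 | step 4 | pyridinium 2-(6,7-dibromo-2-phenyl-1,3,2-benzodioxaborol-5-yl)ethyl sulfate | [O-]S(=O)(=O)OCCc1cc2OB(c3ccccc3)Oc2c(Br)c1Br.c1cc[nH+]cc1
A1 | alternative 1 | 2-(3,4-dimethoxyphenyl)ethanol | COc1ccc(CCO)cc1OC
A2 | alternative 1 | 2-(2,3-dibromo-4,5-dimethoxyphenyl)ethanol | COc1cc(CCO)c(Br)c(Br)c1OC
A3 | alternative 1 | 2-(2,6-dibromo-3,4-dimethoxyphenyl)ethanol | COc1cc(Br)c(CCO)c(Br)c1OC
A4 | alternative 2 | 4-hydroxy-3-methoxybenzaldehyde (vanillin) | COc1cc(C=O)ccc1O
A5 | alternative 2 | 2,3-dibromo-4,5-dimethoxybenzaldehyde | COc1cc(C=O)c(Br)c(Br)c1OC
A6 | alternative 3 | tert-butyl[2-(4-methoxyfuran-2-yl)ethoxy]dimethylsilane | COc1coc(CCO[Si](C)(C)C(C)(C)C)c1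
A7 | alternative 3 | dibromoacetylene (1,2-dibromoethyne) | BrC#CBr
A8 | alternative 3 | 2,3-dibromo-4-[2-(tert-butyldimethylsilyloxy)ethyl]-6-methoxyphenol | COc1cc(CCO[Si](C)(C)C(C)(C)C)c(Br)c(Br)c1O
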